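**Strategy**

The route rests on cutting the seven-membered ring at C4–C5 (azulene numbering), between the ester-bearing carbinol carbon and the neighbouring CH2. The target hides a homoallylic alcohol, O–C4–C5–C6=C7, inside that ring, with the C4 oxygen syn to the C3 hydroxyl. A chelation-controlled intramolecular Hosomi–Sakurai allylation exploits both features: in one operation it closes the cycloheptene, fixes the position of the C6=C7 double bond and sets C4. Its precursor is a monocyclic cyclopentane that carries the tertiary C3 carbinol, a cis formyl group at C3a and, on the quaternary C8a, a methallyl-type side chain silylated on the future C7.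

Key step: step 7

Remark: the silyl-bearing side-chain carbon is carried as a mixture of both configurations from step 2 to step 6 and becomes sp2 in step 7. The ligand enantiomer in step 3 is assumed to be the one that gives the (R)-configured quaternary centre.

**Route**

Step 1
Reactants: 1 3-ethoxycyclopent-2-en-1-one; 2 (E)-(2-bromoethenyl)trimethylsilane
Product: 5 3-[(E)-2-(trimethylsilyl)ethenyl]cyclopent-2-en-1-one, via vinyl Grignard reagent 3 (not isolated), via bromomagnesium alkoxide adduct 4 (not isolated)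
Conditions: Mg, THF, reflux; then 1, 0 °C; then 1 M HCl, rt
Reagents that add atoms: water, O
Why: Stork–Danheiser transposition: the Grignard reagent adds 1,2 to the vinylogous ester, and acid hydrolysis of the enol ether with loss of water moves the carbonyl group to give the 3-alkenyl enone with the (E)-vinylsilane intact.

Step 2
Reactants: 5 3-[(E)-2-(trimethylsilyl)ethenyl]cyclopent-2-en-1-one; 6 prop-1-en-2-ylmagnesium bromide
Product: 9 3-[3-methyl-2-(trimethylsilyl)but-3-en-1-yl]cyclopent-2-en-1-one (racemate), via bromomagnesium dienolate 7 (not isolated), via deconjugated ketone 8 (not isolated)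
Conditions: CuBr·SMe2 (10 mol %), THF, −40 °C; aq NH4Cl; then DBU (cat.), CH2Cl2, rt
Reagents that add atoms: none
Why: Copper-catalysed 1,6-conjugate addition: the cuprate should attack the silyl-bearing δ-carbon instead of the fully substituted β-carbon, as cuprates do with β-silyl enones, and base returns the double bond to conjugation; the new silyl-bearing centre forms as a racemate, which does not matter because it becomes sp2 in step 7.

Step 3
Reactants: 9 3-[3-methyl-2-(trimethylsilyl)but-3-en-1-yl]cyclopent-2-en-1-one; 10 trimethylaluminium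
Product: 12 trimethyl({(3R)-3-methyl-3-[3-methyl-2-(trimethylsilyl)but-3-en-1-yl]cyclopent-1-en-1-yl}oxy)silane, via dimethylaluminium enolate 11 (not isolated)
Conditions: Me3Al, Cu(O2CC4H3S) (copper thiophene-2-carboxylate, 5 mol %), O,O'-(1,1'-binaphthalene-2,2'-diyl) N,N-bis(1-phenylethyl)phosphoramidite (single stereoisomer, 10 mol %), Et2O, −30 °C; then Me3SiOTf, −30 to 0 °C
Reagents that add atoms: trimethylsilyl trifluoromethanesulfonate, C[Si](C)(C)OS(=O)(=O)C(F)(F)F
Why: Copper-catalysed asymmetric conjugate addition of trimethylaluminium to a β-substituted cyclopentenone should set the quaternary centre (R) under ligand control, and silylation of the aluminium enolate keeps the enolate regiochemistry next to that centre.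

Step 4
Reactants: 12 trimethyl({(3R)-3-methyl-3-[3-methyl-2-(trimethylsilyl)but-3-en-1-yl]cyclopent-1-en-1-yl}oxy)silane; 13 formaldehyde (gas, from cracked paraformaldehyde)
Product: 16 (2S,3R)-3-methyl-3-[3-methyl-2-(trimethylsilyl)but-3-en-1-yl]-2-{[(triethylsilyl)oxy]methyl}cyclopentan-1-one, via lithium enolate 14 (not isolated), via lithium aldolate 15 (not isolated)
Conditions: MeLi, THF, 0 °C; CH2O (g), −78 °C; then Et3SiCl, −78 to 0 °C
Reagents that add atoms: chlorotriethylsilane, CC[Si](CC)(CC)Cl
Why: Methyllithium releases the regiodefined lithium enolate, whose aldol reaction with monomeric formaldehyde should occur on the face opposite the bulkier β-branched silylated side chain and so place the CH2O arm cis to methyl (2S); silylation in the same flask blocks retro-aldol cleavage.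

Step 5
Reactants: 16 (2S,3R)-3-methyl-3-[3-methyl-2-(trimethylsilyl)but-3-en-1-yl]-2-{[(triethylsilyl)oxy]methyl}cyclopentan-1-one; 17 propan-2-ylmagnesium chloride
Product: 18 (1R,2S,3R)-3-methyl-3-[3-methyl-2-(trimethylsilyl)but-3-en-1-yl]-1-(propan-2-yl)-2-{[(triethylsilyl)oxy]methyl}cyclopentan-1-ol
Conditions: i-PrMgCl, LaCl3·2LiCl (1 equiv), THF, 0 °C; aq NH4Cl
Reagents that add atoms: none
Why: Lanthanum-assisted Grignard 1,2-addition (enolisation suppressed) should take place trans to the adjacent silyloxymethyl group, because the two substituents on the quaternary carbon shield both faces about equally, which puts the new hydroxyl cis to the CH2O arm (1R).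

Step 6
Reactants: 18 (1R,2S,3R)-3-methyl-3-[3-methyl-2-(trimethylsilyl)but-3-en-1-yl]-1-(propan-2-yl)-2-{[(triethylsilyl)oxy]methyl}cyclopentan-1-ol
Product: 20 (1R,2R,5R)-2-hydroxy-5-methyl-5-[3-methyl-2-(trimethylsilyl)but-3-en-1-yl]-2-(propan-2-yl)cyclopentane-1-carbaldehyde, via alkoxysulfonium chloride 19 (not isolated)
Conditions: (COCl)2, DMSO, CH2Cl2, −78 to −40 °C; Et3N, −78 to 0 °C
Reagents that add atoms: none
Why: Under Swern oxidation conditions a primary triethylsilyl ether is converted directly into the aldehyde through the alkoxysulfonium salt, while the tertiary alcohol cannot be oxidised; any epimerisation next to the formyl group would lead to the same isomer, the one with the formyl group trans to isopropyl and to the side chain.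

Step 7
Reactants: 20 (1R,2R,5R)-2-hydroxy-5-methyl-5-[3-methyl-2-(trimethylsilyl)but-3-en-1-yl]-2-(propan-2-yl)cyclopentane-1-carbaldehyde
Product: 22 (3R,3aS,4R,8aR)-6,8a-dimethyl-3-(propan-2-yl)-1,2,3,3a,4,5,8,8a-octahydroazulene-3,4-diol, via chloro(methyl)aluminium alkoxide chelate 21 (not isolated)
Conditions: Me2AlCl (2.2 equiv), CH2Cl2 (0.005 M), −78 to −20 °C; aq KNaC4H4O6 (potassium sodium tartrate)
Reagents that add atoms: none
Why: Dimethylaluminium chloride first turns the tertiary hydroxyl into a chloro(methyl)aluminium alkoxide (methane is lost, no protic acid forms), and this internal Lewis acid binds the aldehyde oxygen in a six-membered chelate. The terminal CH2 of the allylsilane then attacks the activated carbonyl carbon in an anti-SE2' fashion to give a β-silyl cation that loses chlorotrimethylsilane; this is an intramolecular Hosomi–Sakurai allylation under chelation control, closest to known allylsilane–aldehyde cyclisations to cycloheptenols and to chelation-controlled additions to β-alkoxy aldehydes. The seven-membered ring closes by a 7-exo-trig attack on the carbonyl group with the whole allyl unit inside the new ring, and because silicon sits on the ring-side allylic carbon the double bond can only appear at C6=C7. The new carbinol centre (4R) is controlled by the chelate: it holds the carbonyl oxygen on the side of the C3 oxygen, so the alkene, which must approach from the face of C8a that carries the tether, adds to the aldehyde face that leaves the two oxygens syn. Both epimers at the silyl-bearing carbon can place silicon anti to the forming bond and should converge on one product. The step needs attack through the γ-carbon of the allylsilane, secured by β-silyl cation stabilisation, and ring closure ahead of intermolecular reaction or retro-aldol cleavage, secured by high dilution and low temperature.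

Step 8
Reactants: 22 (3R,3aS,4R,8aR)-6,8a-dimethyl-3-(propan-2-yl)-1,2,3,3a,4,5,8,8a-octahydroazulene-3,4-diol; 23 4-(chlorocarbonyl)phenyl acetate
Product: 24 (3R,3aS,4R,8aR)-3-hydroxy-6,8a-dimethyl-3-(propan-2-yl)-1,2,3,3a,4,5,8,8a-octahydroazulen-4-yl 4-(acetyloxy)benzoate
Conditions: pyridine, DMAP (0.2 equiv), CH2Cl2, 0 °C to rt
Reagents that add atoms: none
Why: Nucleophilic-catalysis acylation should occur only at the secondary hydroxyl, the tertiary one being too hindered, and the acetate masks the phenol so that the acid chloride cannot react with itself.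

Step 9
Reactants: 24 (3R,3aS,4R,8aR)-3-hydroxy-6,8a-dimethyl-3-(propan-2-yl)-1,2,3,3a,4,5,8,8a-octahydroazulen-4-yl 4-(acetyloxy)benzoate
Product: 25 (3R,3aS,4R,8aR)-3-hydroxy-6,8a-dimethyl-3-(propan-2-yl)-1,2,3,3a,4,5,8,8a-octahydroazulen-4-yl 4-hydroxybenzoate
Conditions: NH4OAc, MeOH/H2O (4:1), rt
Reagents that add atoms: none
Why: An aryl acetate is far more electrophilic than the hindered secondary benzoate, so mild transesterification should remove only the phenolic acetyl group and leave the ester and all stereocentres untouched.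

**Compound list**

1 | 3-ethoxycyclopent-2-en-1-one | CCOC1=CC(=O)CC1 | starting material
2 | (E)-(2-bromoethenyl)trimethylsilane | C[Si](C)(C)/C=C/Br | starting material
3 | [(E)-2-(trimethylsilyl)ethenyl]magnesium bromide | C[Si](C)(C)/C=C/[Mg]Br | intermediate
4 | bromomagnesium 3-ethoxy-1-[(E)-2-(trimethylsilyl)ethenyl]cyclopent-2-en-1-olate | CCOC1=CC(O[Mg]Br)(/C=C/[Si](C)(C)C)CC1 | intermediate
5 | 3-[(E)-2-(trimethylsilyl)ethenyl]cyclopent-2-en-1-one | O=C1C=C(/C=C/[Si](C)(C)C)CC1 | intermediate
6 | prop-1-en-2-ylmagnesium bromide | CC(=C)[Mg]Br | starting material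
7 | bromomagnesium 3-[3-methyl-2-(trimethylsilyl)but-3-en-1-ylidene]cyclopent-1-en-1-olate | C=C(C)C([Si](C)(C)C)C=C1CCC(O[Mg]Br)=C1 | intermediate
8 | 3-[3-methyl-2-(trimethylsilyl)but-3-en-1-ylidene]cyclopentan-1-one | C=C(C)C([Si](C)(C)C)C=C1CCC(=O)C1 | intermediate
9 | 3-[3-methyl-2-(trimethylsilyl)but-3-en-1-yl]cyclopent-2-en-1-one (racemate) | C=C(C)C([Si](C)(C)C)CC1=CC(=O)CC1 | intermediate
10 | trimethylaluminium | C[Al](C)C | starting material
11 | dimethyl({(3R)-3-methyl-3-[3-methyl-2-(trimethylsilyl)but-3-en-1-yl]cyclopent-1-en-1-yl}oxy)alumane (both epimers at the silyl-bearing carbon) | C=C(C)C([Si](C)(C)C)C[C@@]1(C)CCC(O[Al](C)C)=C1 | intermediate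
12 | trimethyl({(3R)-3-methyl-3-[3-methyl-2-(trimethylsilyl)but-3-en-1-yl]cyclopent-1-en-1-yl}oxy)silane (both epimers at the silyl-bearing carbon) | C=C(C)C([Si](C)(C)C)C[C@@]1(C)CCC(O[Si](C)(C)C)=C1 | intermediate
13 | formaldehyde | C=O | starting material
14 | lithium (3R)-3-methyl-3-[3-methyl-2-(trimethylsilyl)but-3-en-1-yl]cyclopent-1-en-1-olate | C=C(C)C([Si](C)(C)C)C[C@@]1(C)CCC(O[Li])=C1 | intermediate
15 | lithium {(1S,2R)-2-methyl-2-[3-methyl-2-(trimethylsilyl)but-3-en-1-yl]-5-oxocyclopentyl}methanolate | C=C(C)C([Si](C)(C)C)C[C@@]1(C)CCC(=O)[C@@H]1CO[Li] | intermediate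
16 | (2S,3R)-3-methyl-3-[3-methyl-2-(trimethylsilyl)but-3-en-1-yl]-2-{[(triethylsilyl)oxy]methyl}cyclopentan-1-one (both epimers at the silyl-bearing carbon) | C=C(C)C([Si](C)(C)C)C[C@@]1(C)CCC(=O)[C@@H]1CO[Si](CC)(CC)CC | intermediate
17 | propan-2-ylmagnesium chloride | CC(C)[Mg]Cl | starting material
18 | (1R,2S,3R)-3-methyl-3-[3-methyl-2-(trimethylsilyl)but-3-en-1-yl]-1-(propan-2-yl)-2-{[(triethylsilyl)oxy]methyl}cyclopentan-1-ol (both epimers at the silyl-bearing carbon) | C=C(C)C([Si](C)(C)C)C[C@@]1(C)CC[C@@](O)(C(C)C)[C@@H]1CO[Si](CC)(CC)CC | intermediate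
19 | ({(1S,2R,5R)-2-hydroxy-5-methyl-5-[3-methyl-2-(trimethylsilyl)but-3-en-1-yl]-2-(propan-2-yl)cyclopentyl}methoxy)dimethylsulfonium chloride | C=C(C)C([Si](C)(C)C)C[C@@]1(C)CC[C@@](O)(C(C)C)[C@@H]1CO[S+](C)C.[Cl-] | intermediate
20 | (1R,2R,5R)-2-hydroxy-5-methyl-5-[3-methyl-2-(trimethylsilyl)but-3-en-1-yl]-2-(propan-2-yl)cyclopentane-1-carbaldehyde (both epimers at the silyl-bearing carbon) | C=C(C)C([Si](C)(C)C)C[C@@]1(C)CC[C@@](O)(C(C)C)[C@@H]1C=O | intermediate
21 | chloro(methyl)aluminium (1R,2R,3R)-2-formyl-3-methyl-3-[3-methyl-2-(trimethylsilyl)but-3-en-1-yl]-1-(propan-2-yl)cyclopentan-1-olate | C=C(C)C([Si](C)(C)C)C[C@@]1(C)CC[C@@](O[Al](C)Cl)(C(C)C)[C@@H]1C=O | intermediate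
22 | (3R,3aS,4R,8aR)-6,8a-dimethyl-3-(propan-2-yl)-1,2,3,3a,4,5,8,8a-octahydroazulene-3,4-diol | CC1=CC[C@@]2(C)CC[C@@](O)(C(C)C)[C@@H]2[C@H](O)C1 | intermediate
23 | 4-(chlorocarbonyl)phenyl acetate | CC(=O)Oc1ccc(cc1)C(Cl)=O | starting material
24 | (3R,3aS,4R,8aR)-3-hydroxy-6,8a-dimethyl-3-(propan-2-yl)-1,2,3,3a,4,5,8,8a-octahydroazulen-4-yl 4-(acetyloxy)benzoate | CC1=CC[C@@]2(C)CC[C@@](O)(C(C)C)[C@@H]2[C@H](OC(=O)c2ccc(OC(C)=O)cc2)C1 | intermediate
25 | (3R,3aS,4R,8aR)-3-hydroxy-6,8a-dimethyl-3-(propan-2-yl)-1,2,3,3a,4,5,8,8a-octahydroazulen-4-yl 4-hydroxybenzoate | CC1=CC[C@@]2(C)CC[C@@](O)(C(C)C)[C@@H]2[C@H](OC(=O)c2ccc(O)cc2)C1 | target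

**Step count and risks**

Total step count: 9. Longest linear sequence: 9 steps (from 1 and 2 to 25).

Steps most likely to fail:

Step 7 (key step). The aluminium chelate may fail to control the aldehyde face, so that attack through an open transition state delivers the other configuration at C4; protodesilylation before ring closure is the second risk. The fallback sets out from 20. Cyclisation with the monodentate Lewis acid BF3·OEt2 (CH2Cl2, −78 °C) is expected to give mainly the epimeric diol (3R,3aS,4S,8aR)-6,8a-dimethyl-3-(propan-2-yl)-1,2,3,3a,4,5,8,8a-octahydroazulene-3,4-diol F1. Oxidation of its secondary alcohol with 1,1,1-triacetoxy-1,1-dihydro-1,2-benziodoxol-3(1H)-one (CH2Cl2, NaHCO3) would give the hydroxy ketone (3R,3aR,8aR)-3-hydroxy-6,8a-dimethyl-3-(propan-2-yl)-2,3,3a,5,8,8a-hexahydroazulen-4(1H)-one F2. Reduction with LiBH(s-Bu)3 (THF, −78 °C) should then deliver hydride from the face opposite the axial angular methyl group and give the axial alcohol; the route is rejoined at 22.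

Step 4. Facial selectivity in the attack of formaldehyde on the enolate may be poor, since the neighbouring quaternary carbon offers only methyl against CH2 as the difference. The fallback sets out from 12. A catalyst-controlled Mukaiyama aldol reaction with aqueous formaldehyde [Sc(OTf)3, enantiopure 6,6'-bis(1-hydroxy-2,2-dimethylpropyl)-2,2'-bipyridine, DME/H2O, −20 °C] would let the ligand choose the enolate face and give (2S,3R)-2-(hydroxymethyl)-3-methyl-3-[3-methyl-2-(trimethylsilyl)but-3-en-1-yl]cyclopentan-1-one F3. Silylation (Et3SiCl, imidazole, DMF) returns to the route at 16.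

Step 5. Enolisation of the ketone with β-elimination of the silyloxy group, or reduction of the carbonyl by β-hydride transfer from the secondary Grignard reagent, may take the place of addition. The fallback sets out from 16. Addition of the sp2 reagent 6 (LaCl3·2LiCl, THF, 0 °C), which has no transferable β-hydrogen, would give (1S,2S,3R)-3-methyl-3-[3-methyl-2-(trimethylsilyl)but-3-en-1-yl]-1-(prop-1-en-2-yl)-2-{[(triethylsilyl)oxy]methyl}cyclopentan-1-ol F4. The conditions of step 6 would then give (1R,2S,5R)-2-hydroxy-5-methyl-5-[3-methyl-2-(trimethylsilyl)but-3-en-1-yl]-2-(prop-1-en-2-yl)cyclopentane-1-carbaldehyde F5, and those of step 7 (3S,3aS,4R,8aR)-6,8a-dimethyl-3-(prop-1-en-2-yl)-1,2,3,3a,4,5,8,8a-octahydroazulene-3,4-diol F6. Hydrogenation with RhCl(PPh3)3 (H2, benzene, rt) should reduce the 1,1-disubstituted alkene and spare the trisubstituted ring alkene; the route is rejoined at 22.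

**Further compounds**

F1 | step 7 | (3R,3aS,4S,8aR)-6,8a-dimethyl-3-(propan-2-yl)-1,2,3,3a,4,5,8,8a-octahydroazulene-3,4-diol | CC1=CC[C@@]2(C)CC[C@@](O)(C(C)C)[C@@H]2[C@@H](O)C1
F2 | step 7 | (3R,3aR,8aR)-3-hydroxy-6,8a-dimethyl-3-(propan-2-yl)-2,3,3a,5,8,8a-hexahydroazulen-4(1H)-one | CC1=CC[C@@]2(C)CC[C@@](O)(C(C)C)[C@@H]2C(=O)C1
F3 | step 4 | (2S,3R)-2-(hydroxymethyl)-3-methyl-3-[3-methyl-2-(trimethylsilyl)but-3-en-1-yl]cyclopentan-1-one | C=C(C)C([Si](C)(C)C)C[C@@]1(C)CCC(=O)[C@@H]1CO
F4 | step 5 | (1S,2S,3R)-3-methyl-3-[3-methyl-2-(trimethylsilyl)but-3-en-1-yl]-1-(prop-1-en-2-yl)-2-{[(triethylsilyl)oxy]methyl}cyclopentan-1-ol | C=C(C)C([Si](C)(C)C)C[C@@]1(C)CC[C@@](O)(C(C)=C)[C@@H]1CO[Si](CC)(CC)CC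
F5 | step 5 | (1R,2S,5R)-2-hydroxy-5-methyl-5-[3-methyl-2-(trimethylsilyl)but-3-en-1-yl]-2-(prop-1-en-2-yl)cyclopentane-1-carbaldehyde | C=C(C)C([Si](C)(C)C)C[C@@]1(C)CC[C@@](O)(C(C)=C)[C@@H]1C=O
F6 | step 5 | (3S,3aS,4R,8aR)-6,8a-dimethyl-3-(prop-1-en-2-yl)-1,2,3,3a,4,5,8,8a-octahydroazulene-3,4-diol | CC1=CC[C@@]2(C)CC[C@@](O)(C(C)=C)[C@@H]2[C@H](O)C1
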